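**Assumptions (one line each)**
- Oppositin (C24H20O7) has no stereocentre, and the biaryl axis is not configurationally stable because the pyranone has no ortho substituents. The "single enantiomer" requirement is therefore moot, and no stereochemistry needs to be set.
- 4-Bromo-3,5-dimethoxybenzaldehyde, benzaldehyde and maltol are commercial.
- Ir-catalysed C–H borylation of 8 is assumed to go at C6, the most acidic α-oxy C–H.

**Retrosynthesis**
1. The biaryl bond (flavone C6 to pyranone C6) is made last by Suzuki coupling of 6-bromo-5,7-dimethoxyflavone with a pyranone-6-Bpin.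
2. The pyranone partner comes from commercial maltol by O-methylation and then Ir-catalysed C6–H borylation, so no pyranone ring has to be built.
3. The flavone C-ring is formed from a 2'-hydroxychalcone by oxidative cyclisation.
4. The chalcone comes from Claisen–Schmidt condensation of 5'-bromo-2'-hydroxy-4',6'-dimethoxyacetophenone with benzaldehyde.
5. That acetophenone comes from Nencki acylation of 4-bromo-3,5-dimethoxyphenol, which comes from Dakin oxidation of the commercial aldehyde.
6. The bromine sits between the two OMe groups from the start, so C6 regiochemistry is fixed. The C ring is formed before the final biaryl coupling.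

**Step 1**
Reactants: 1, 4-bromo-3,5-dimethoxybenzaldehyde
Product: 2, 4-bromo-3,5-dimethoxyphenol
Conditions: (i) mCPBA, CH2Cl2, 0 °C to rt; (ii) K2CO3, MeOH, rt
Reagents that add atoms: mCPBA, O=C(OO)c1cccc(Cl)c1 (supplies the phenol oxygen)
Why: Baeyer–Villiger/Dakin oxidation moves the electron-rich aryl group to oxygen to give the aryl formate, and methanolysis releases the phenol. No stereocentre is involved.

**Step 2**
Reactants: 2, 4-bromo-3,5-dimethoxyphenol
Product: 3, 1-(5-bromo-2-hydroxy-4,6-dimethoxyphenyl)ethan-1-one
Conditions: AcOH, BF3·OEt2, 90 °C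
Reagents that add atoms: acetic acid, CC(=O)O (supplies the acetyl group)
Why: Nencki-type ortho-C-acylation is directed by the phenol OH. The two ortho positions are equivalent, so only one regioisomer forms, and the Br stays between the two OMe groups.

**Step 3**
Reactants: 3, plus 4, benzaldehyde
Product: 5, (E)-1-(5-bromo-2-hydroxy-4,6-dimethoxyphenyl)-3-phenylprop-2-en-1-one
Conditions: KOH (aq), EtOH, rt
Reagents that add atoms: none (benzaldehyde is the numbered reactant)
Why: Claisen–Schmidt aldol condensation gives the (E)-2'-hydroxychalcone, and this alkene geometry is lost in the next step.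

**Step 4**
Reactants: 5, the chalcone
Product: 6, 6-bromo-5,7-dimethoxy-2-phenyl-4H-chromen-4-one
Conditions: I2 (cat.), DMSO, 130 °C
Reagents that add atoms: none
Why: I2/DMSO effects oxa-Michael cyclisation to the flavanone and then oxidation, giving the flavone directly (Ar–Br and OMe groups are inert). There is no stereocentre in the product.

**Step 5**
Reactants: 7, maltol (3-hydroxy-2-methyl-4H-pyran-4-one)
Product: 8, 3-methoxy-2-methyl-4H-pyran-4-one
Conditions: MeI, K2CO3, acetone, reflux
Reagents that add atoms: iodomethane, CI (supplies the methyl group)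
Why: Williamson O-methylation of the enolic OH; the pyranone is unchanged.

**Step 6**
Reactants: 8, 3-methoxy-2-methyl-4H-pyran-4-one
Product: 9, 2-(3-methoxy-2-methyl-4-oxo-4H-pyran-6-yl)-4,4,5,5-tetramethyl-1,3,2-dioxaborolane (pyranone 6-Bpin)
Conditions: [Ir(cod)OMe]2 (1.5 mol%), dtbpy (3 mol%), B2pin2, THF, 80 °C
Reagents that add atoms: bis(pinacolato)diboron, CC1(C)OB(OC1(C)C)B1OC(C)(C)C(C)(C)O1 (supplies the Bpin group)
Why: Ir-catalysed C–H borylation favours the most acidic, least hindered α-oxy C–H (C6). C2 is blocked by methyl, and C5 is deactivated because it lies α to the carbonyl.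

**Step 7**
Reactants: 6, the aryl bromide, plus 9, the pyranone-Bpin
Product: 10, oppositin, 6-(3-methoxy-2-methyl-4-oxo-4H-pyran-6-yl)-5,7-dimethoxyflavone
Conditions: Pd2(dba)3, SPhos, K3PO4, 1,4-dioxane/H2O, 100 °C
Reagents that add atoms: none (the atoms come from the two numbered reactants)
Why: Suzuki–Miyaura coupling with a bulky biaryl phosphine ligand handles the di-ortho-methoxy-substituted aryl bromide, and the product is achiral.

**Compound list**

| No. | Name | SMILES | Role |
|---|---|---|---|
| 1 | 4-Bromo-3,5-dimethoxybenzaldehyde | COc1cc(C=O)cc(OC)c1Br | starting material |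
| 2 | 4-Bromo-3,5-dimethoxyphenol | COc1cc(O)cc(OC)c1Br | intermediate |
| 3 | 1-(5-Bromo-2-hydroxy-4,6-dimethoxyphenyl)ethanone | CC(=O)c1c(O)cc(OC)c(Br)c1OC | intermediate |
| 4 | Benzaldehyde | O=Cc1ccccc1 | starting material |
| 5 | (E)-5'-Bromo-2'-hydroxy-4',6'-dimethoxychalcone | COc1cc(O)c(C(=O)/C=C/c2ccccc2)c(OC)c1Br | intermediate |
| 6 | 6-Bromo-5,7-dimethoxyflavone | COc1cc2oc(-c3ccccc3)cc(=O)c2c(OC)c1Br | intermediate |
| 7 | Maltol | Cc1occc(=O)c1O | starting material |
| 8 | 3-Methoxy-2-methyl-4H-pyran-4-one | COc1c(C)occc1=O | intermediate |
| 9 | Pyranone-6-Bpin | COc1c(C)oc(B2OC(C)(C)C(C)(C)O2)cc1=O | intermediate |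
| 10 | Oppositin (achiral, so no stereodescriptors) | COc1cc2oc(-c3ccccc3)cc(=O)c2c(OC)c1-c1cc(=O)c(OC)c(C)o1 | target |

**Totals**
- Total steps: 7.
- Longest linear sequence: 5 steps (1 → 2 → 3 → 5 → 6 → 10).

**Three steps most likely to fail**
1. **Step 6, C6 borylation of 8.** It may give C5 or mixed borylation, or the α-oxy Bpin may protodeboronate. Fallback: drop pyranone C–H metalation and use Minisci-type radical arylation of protonated 8, with an aryl radical generated from the flavone-6-boronic acid (made from 6) by AgNO3/K2S2O8.
2. **Step 7, hindered Suzuki coupling.** The di-ortho-OMe aryl bromide and the α-oxy heteroaryl boronate may give poor conversion. Fallback: build the pyranone de novo on the flavone. Convert 6 to the 6-acetylflavone (Stille with tributyl(1-ethoxyvinyl)tin, then H3O+), do a Claisen acylation with methyl 2-methoxy-3-oxobutanoate, and close the ring by acid cyclodehydration.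
3. **Step 1, Dakin oxidation.** H-migration could give the benzoic acid instead of the phenol. Fallback: start from commercial 2'-hydroxy-4',6'-dimethoxyacetophenone, iodinate with NIS, and separate the 5'-iodo isomer from the 3'-iodo isomer. Then continue from Step 3 with the iodo compound and couple at the end.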